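(The numbers in the tables come from a simulation with made-up constants, noise included.)

I will reckon these flasks by one thing: the days of contact at 80 °C.

| flask | starting material | partner | temperature | remark | time |
|---|---|---|---|---|---|
| blue | 0.020 M | 5 equiv | 65 °C | run made earlier |  |
| grey | 0.020 M | 3.4 equiv | 80 °C | run made earlier |  |
| green | 0.020 M | 7.5 equiv | 65 °C | run made earlier |  |
| Tuesday's | 0.020 M | 5.00 equiv (fed, over 25 h) | 80 °C | all else is in the flask from the start; the feed brings no volume worth counting | 2.5 d |
| Thursday's | 0.020 M (fed, over 25 h) | 5.00 equiv |  | the addition at 40 °C, then warmed to 80 °C; the feed brings no volume worth counting | 2.5 d |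
| Wednesday's | 0.020 M | 5.00 equiv | 80 °C | everything together at the start | 2.5 d |
| Saturday's | 0.020 M (fed, over 25 h) | 5.00 equiv | 80 °C | all else is in the flask from the start; the feed brings no volume worth counting | 2.5 d |
| Monday's | 0.020 M | 5.00 equiv |  | everything together at the start at 40 °C, warmed to 80 °C at 25 h | 2.5 d |

| run | time / d | isomer of the product / % | target / % |
|---|---|---|---|
| blue | 0.208 | 0 | 0 |
| blue | 0.625 | 2.2 | 1.0 |
| blue | 1.04 | 3.5 | 0 |
| blue | 1.67 | 4.5 | 0 |
| blue | 2.50 | 5.5 | 1.2 |
| blue | 4.00 | 10.5 | 0.7 |
| grey | 0.208 | 3.0 | 0 |
| grey | 0.333 | 0.9 | 1.2 |
| grey | 0.500 | 2.3 | 0.2 |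
| grey | 0.833 | 5.4 | 0.9 |
| grey | 1.67 | 10.3 | 1.1 |
| grey | 2.50 | 14.1 | 1.5 |
| green | 0.833 | 3.8 | 2.6 |
| green | 1.67 | 8.0 | 1.0 |
| green | 2.50 | 8.8 | 0.6 |
| green | 4.00 | 16.1 | 1.4 |
| green | 5.00 | 18.1 | 1.5 |

(scatter of a reading: 1 percentage point)

- percentages count the starting material that a species holds: one side product counts as two
- steps thought possible: starting material + tautomer -> side product; partner + tautomer -> target; starting material + partner -> isomer of the product; starting material <-> tautomer

- the flask with the highest amount of isomer of the product, in percent of the starting material charged ("all alike" if they lie within 1.5 percentage points) (Tuesday's / Thursday's / Wednesday's / Saturday's / Monday's / all alike)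
- final isomer of the product, as a percentage of the starting material charged, in Tuesday's
- final isomer of the product, as a percentage of the starting material charged, in Thursday's
- final isomer of the product, as a percentage of the starting material charged, in Wednesday's
- final isomer of the product, as a percentage of the starting material charged, in Saturday's
- final isomer of the product, as a percentage of the starting material charged, in Monday's

Where should such a flask end? With the starting material turned mainly to isomer, I expect. Grey at 2.50 d reads isomer 14.1% against target 1.5%.

Does the partner count? Yes. At 4.00 d, green over blue reads 1.53 in isomer, and the partner charges stand at 1.50. So I take the step as first order in partner. I hold the partner constant at 5.00 equiv, the pseudo-first-order view.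

How fast at 80 °C? Counting isomer as the one loss, I let the fraction of starting material left fall exponentially. Grey's last reading, scaled to 5.00 equiv, gives 0.0894 /d. Call this the hot clock: the rate constant at which that fraction turns to isomer.

Isn't that one reading with a scatter of 1 percentage point? It is, so my figures carry that doubt. The side product was never read, so that loss stays open.

Are these flasks near their end? No: the hot clock's half-life is 7.75 d, longer than the 2.5 d allowed. So I expect contact time to set the answer.

What does a feed cost? In Saturday's, a fed portion of starting material arrives, on average, 0.521 d late. In Tuesday's, the fed partner stands during the feed at half its charge on average, which I reckon as the same loss. Either way, Tuesday's and Saturday's keep 1.98 d of contact.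

And 40 °C? Grey against blue gives a factor 3.22 from 65 °C to 80 °C. Carried down in equal steps, that gives me a cold clock slower by a factor 22.7. I count those hours as nothing, so Monday's and Thursday's keep 1.46 d.

My reckoning: Wednesday's 20.0%, both hot feeds 16.2%, Monday's and Thursday's 12.2%.

The forecast, close to these figures but not equal, names Wednesday's with 19.8%, then Saturday's 16.6%, Tuesday's 16.2%, Monday's 12.5% and Thursday's 12.4%, and of the two hot feeds it says “Feeding either reagent over 25 h cuts effective exposure to about 1.98 d”.

The flasks give Wednesday's 20.8%, the highest, then Saturday's 17.1%, Tuesday's 16.9%, Monday's 13.3% and Thursday's 13.2%.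

    starting material + tautomer → side product (k = 1.10 × 10⁻⁴ /M/s, Ea = 101 kJ/mol)
    partner + tautomer → target (k = 3.20 × 10⁻⁵ /M/s, Ea = 101 kJ/mol)
    starting material + partner → isomer of the product (k = 1.20 × 10⁻⁵ /M/s, Ea = 80.0 kJ/mol)
    starting material ⇌ tautomer (K = 0.0500, k = 6.00 × 10⁻⁶ /s, Ea = 129 kJ/mol, ΔH = 14.0 kJ/mol)
    (constants at 80 °C)

A neighbour of Wednesday's is charged with 0.034 M of starting material, with the equivalents and the time held. The partner stands richer by a factor 1.70, so I reckon the hot clock at 0.152 /d. Over 2.5 d that reckons to 31.6% isomer. The neighbour gives 31.8%, with 4.15% side product at 2.50 d.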